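**Retrosynthetic overview**

- Ring C is a C4 carbonyl held between C4a of ring A and the C3–C2 unit that carries ring B and is bonded to O1. It is cut back to an ortho-iodophenol, carbon monoxide and an arylacetylene (bonds C4a–C4, C4–C3 and O1–C2) at the flavone level. The C2=C3 bond is then reduced enantioselectively to set C2 (S), and the MOM ethers are removed last.
- The ortho-iodophenol comes from phloroglucinol. An N-isopropylcarbamate on the central oxygen directs two ortho-lithiations, one before and one after the side chain is attached, and is then cleaved by base.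
- The C10 side chain and its R stereocentre come from (4R)-limonene 1,2-oxide by ring cleavage, Pinnick oxidation, Wittig methylenation and decarboxylative iodination. It is joined to ring A by a two-electron Negishi coupling of the alkylzinc. The free primary radical of this chain is at once a but-3-enyl and a hex-5-enyl radical, so it is only generated where iodine-atom transfer traps it at once.
- Ring order: rings A and B are bought as arenes; ring C is the only ring formed (step 13).

Key step: step 13

Assumption: the sense of induction of the CuH catalyst in step 14 is not derived here; (S)-DTBM-SEGPHOS is written, and its antipode is taken if a trial on a simple flavone shows that it is the one that delivers hydride to the Re face of C2.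

**Route**

Step 1
Reactants: 1 (4R)-limonene 1,2-oxide (commercial cis/trans mixture)
Product: 2 (3R)-6-oxo-3-(prop-1-en-2-yl)heptanal
Conditions: H5IO6, THF/H2O, 0 °C → rt
Reagents that add atoms: water, O
Why: Acid-promoted opening of the epoxide to the trans-diol and periodate glycol cleavage (Malaprade reaction) cut the C1–C2 bond of the p-menthane ring in one flask; the isopropenyl-bearing stereocentre is remote from the reacting carbons and becomes C3 (R) of 2, and both epoxide diastereomers converge on the same product.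

Step 2
Reactants: 2 (3R)-6-oxo-3-(prop-1-en-2-yl)heptanal
Product: 3 (3R)-6-oxo-3-(prop-1-en-2-yl)heptanoic acid
Conditions: NaClO2, NaH2PO4, 2-methyl-2-butene, t-BuOH/H2O, 0 °C → rt
Reagents that add atoms: sodium chlorite, [Na+].[O-]Cl=O
Why: Pinnick oxidation converts only the aldehyde into the acid, 2-methyl-2-butene removes the hypochlorous acid that would otherwise attack the isopropenyl group, and the stereocentre is β to the new carboxyl group and cannot enolise.

Step 3
Reactants: 3 (3R)-6-oxo-3-(prop-1-en-2-yl)heptanoic acid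
Product: 4 (3R)-6-methyl-3-(prop-1-en-2-yl)hept-6-enoic acid
Conditions: Ph3PCH3Br, KOtBu (excess), THF, 0 °C → rt; aq. HCl work-up
Reagents that add atoms: methyltriphenylphosphonium bromide, C[P+](c1ccccc1)(c1ccccc1)c1ccccc1.[Br-]
Why: Wittig methylenation of the methyl ketone with excess ylide, which first converts the acid into the unreactive carboxylate; the stereocentre is γ to the ketone and is not affected.

Step 4
Reactants: 4 (3R)-6-methyl-3-(prop-1-en-2-yl)hept-6-enoic acid
Product: 6 (3S)-3-(iodomethyl)-2,6-dimethylhepta-1,6-diene, via Barton ester 5 (not isolated)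
Conditions: N-hydroxypyridine-2-thione, DCC, DMAP (cat.), CH2Cl2, 0 °C, dark; then CHI3, hν (tungsten lamp), rt
Reagents that add atoms: iodoform, IC(I)I
Why: Barton decarboxylation with iodine-atom transfer (iododecarboxylation): thiohydroxamate ester 5 fragments under visible light to CO2 and the primary radical, which is expected to take iodine from iodoform far faster than it can rearrange as a but-3-enyl radical (1,2-vinyl shift) or cyclise as a hex-5-enyl radical, so constitution and configuration are kept (the descriptor is S only because CH2I now outranks isopropenyl).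

Step 5
Reactants: 7 phloroglucinol
Product: 8 3,5-bis(methoxymethoxy)phenol
Conditions: MOMCl (2 equiv), i-Pr2NEt, DMF, 0 °C → rt
Reagents that add atoms: chloromethyl methyl ether, COCCl
Why: Williamson-type O-alkylation under statistical control: with two equivalents of MOMCl the bis-ether should be the main component and is separated from the mono- and tris-ethers, which can be recycled.

Step 6
Reactants: 8 3,5-bis(methoxymethoxy)phenol
Product: 9 3,5-bis(methoxymethoxy)phenyl N-isopropylcarbamate
Conditions: i-PrNCO, Et3N (cat.), CH2Cl2, rt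
Reagents that add atoms: isopropyl isocyanate, CC(C)N=C=O
Why: Base-catalysed addition of the phenol to the isocyanate (carbamoylation) installs a directing group that is stronger than OMOM and, having an N–H, can later be removed by mild base.

Step 7
Reactants: 9 3,5-bis(methoxymethoxy)phenyl N-isopropylcarbamate
Product: 13 2-iodo-3,5-bis(methoxymethoxy)phenyl N-isopropylcarbamate, via N-silyl carbamate 10 (not isolated), via aryllithium 11 (not isolated), via N-silyl aryl iodide 12 (not isolated)
Conditions: TMSOTf, TMEDA, Et2O, rt; s-BuLi, TMEDA, −78 °C; ICH2CH2I, THF, −78 °C → rt; aq. NH4Cl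
Reagents that add atoms: 1,2-diiodoethane, ICCI
Why: Directed ortho-metalation: transient N-silylation masks the carbamate N–H (the amine-buffered silyl triflate is consumed there and should not activate the MOM ethers), the carbamate and the neighbouring OMOM group direct s-BuLi cooperatively to C2 in preference to C4 between the two weaker OMOM groups, iodine is transferred from 1,2-diiodoethane at −78 °C before an anionic ortho-Fries rearrangement can set in, and the N–Si bond is hydrolysed on work-up.

Step 8
Reactants: 6 (3S)-3-(iodomethyl)-2,6-dimethylhepta-1,6-diene; 13 2-iodo-3,5-bis(methoxymethoxy)phenyl N-isopropylcarbamate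
Product: 15 2-[(2R)-5-methyl-2-(prop-1-en-2-yl)hex-5-en-1-yl]-3,5-bis(methoxymethoxy)phenyl N-isopropylcarbamate, via alkylzinc iodide 14 (not isolated)
Conditions: 6, Zn dust, LiCl, THF, 40 °C; then 13, Pd(OAc)2 (2 mol %), SPhos (4 mol %), THF, 50 °C
Reagents that add atoms: none
Why: Negishi coupling: LiCl-promoted insertion of zinc into the primary C–I bond gives alkylzinc 14, and the Pd/SPhos catalyst joins it to the doubly ortho-substituted aryl iodide by oxidative addition, transmetalation and reductive elimination faster than β-hydride elimination, so the β-stereocentre and both alkenes are kept and the carbamate N–H is tolerated (descriptor R again, the spatial arrangement being unchanged).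

Step 9
Reactants: 15 2-[(2R)-5-methyl-2-(prop-1-en-2-yl)hex-5-en-1-yl]-3,5-bis(methoxymethoxy)phenyl N-isopropylcarbamate
Product: 19 2-iodo-6-[(2R)-5-methyl-2-(prop-1-en-2-yl)hex-5-en-1-yl]-3,5-bis(methoxymethoxy)phenyl N-isopropylcarbamate, via N-silyl carbamate 16 (not isolated), via aryllithium 17 (not isolated), via N-silyl aryl iodide 18 (not isolated)
Conditions: TMSOTf, TMEDA, Et2O, rt; s-BuLi, TMEDA, −78 °C; ICH2CH2I, THF, −78 °C → rt; aq. NH4Cl
Reagents that add atoms: 1,2-diiodoethane, ICCI
Why: Second directed ortho-metalation under the same transient N-silylation: only C6 lies between the carbamate and an OMOM group, so lithiation there should prevail over C4 and over the benzylic and allylic C–H bonds at −78 °C, and 1,2-diiodoethane iodinates the aryllithium without adding to the alkenes.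

Step 10
Reactants: 19 2-iodo-6-[(2R)-5-methyl-2-(prop-1-en-2-yl)hex-5-en-1-yl]-3,5-bis(methoxymethoxy)phenyl N-isopropylcarbamate
Product: 20 2-iodo-6-[(2R)-5-methyl-2-(prop-1-en-2-yl)hex-5-en-1-yl]-3,5-bis(methoxymethoxy)phenol
Conditions: NaOH (2 M aq.), EtOH, 50 °C
Reagents that add atoms: none
Why: Base cleavage of the N-monoalkyl carbamate by the E1cB pathway (N–H deprotonation, loss of the phenoxide, hydrolysis of the isocyanate); MOM ethers, aryl iodide and alkenes are stable to hydroxide.

Step 11
Reactants: 21 2,4-dihydroxybenzaldehyde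
Product: 22 2,4-bis(methoxymethoxy)benzaldehyde
Conditions: MOMCl (excess), i-Pr2NEt, CH2Cl2, 0 °C → 40 °C
Reagents that add atoms: chloromethyl methyl ether, COCCl
Why: Williamson-type MOM protection of both phenols, the hydrogen-bonded 2-OH requiring excess reagent and gentle warming.

Step 12
Reactants: 22 2,4-bis(methoxymethoxy)benzaldehyde
Product: 23 1-ethynyl-2,4-bis(methoxymethoxy)benzene
Conditions: dimethyl (1-diazo-2-oxopropyl)phosphonate, K2CO3, MeOH, rt
Reagents that add atoms: dimethyl (1-diazo-2-oxopropyl)phosphonate, CC(=O)C(=[N+]=[N-])P(=O)(OC)OC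
Why: Seyferth–Gilbert homologation in the Ohira–Bestmann variant: methanolysis of the reagent gives the diazomethylphosphonate anion, which olefinates the aldehyde and loses N2 with 1,2-hydrogen shift to the terminal alkyne under a carbonate base that leaves the MOM ethers intact.

Step 13
Reactants: 20 2-iodo-6-[(2R)-5-methyl-2-(prop-1-en-2-yl)hex-5-en-1-yl]-3,5-bis(methoxymethoxy)phenol; 23 1-ethynyl-2,4-bis(methoxymethoxy)benzene; 24 carbon monoxide
Product: 27 2-[2,4-bis(methoxymethoxy)phenyl]-5,7-bis(methoxymethoxy)-8-[(2R)-5-methyl-2-(prop-1-en-2-yl)hex-5-en-1-yl]-4H-chromen-4-one, via ynone 25 (not isolated), via enaminone 26 (not isolated)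
Conditions: PdCl2(PPh3)2 (5 mol %), CO (20 bar), Et2NH, 120 °C
Reagents that add atoms: none
Why: PdCl2(PPh3)2 is reduced in situ to zerovalent palladium, which adds oxidatively to the C–I bond of 20; CO insertion gives the aroyl–palladium iodide, and amine-assisted transfer of the acetylide of 23 followed by reductive elimination forms C4a–C4 and C4–C3 in ynone 25. Diethylamine then adds to the ynone to give enaminone 26, and the neighbouring phenol closes ring C by conjugate addition and loss of diethylamine, forming O1–C2. The closest known reaction type is the palladium-catalysed carbonylative coupling and annulation of ortho-iodophenols with terminal alkynes to chromones and flavones. Ring C (the pyranone) closes in the 6-endo mode, as an addition–elimination at the β-carbon of the enaminone; no stereocentre is formed and the side-chain centre is not involved. The step needs carbonylative over direct alkyne coupling, secured by the CO pressure and the absence of copper, and 6-endo over 5-exo (aurone) closure, secured by the enaminone pathway that the secondary amine opens. The isolated 1,1-disubstituted alkenes of the side chain are not expected to compete with the alkyne for the acyl–palladium species, and the MOM ethers are stable to the basic medium.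

Step 14
Reactants: 27 2-[2,4-bis(methoxymethoxy)phenyl]-5,7-bis(methoxymethoxy)-8-[(2R)-5-methyl-2-(prop-1-en-2-yl)hex-5-en-1-yl]-4H-chromen-4-one
Product: 29 (2S)-2-[2,4-bis(methoxymethoxy)phenyl]-5,7-bis(methoxymethoxy)-8-[(2R)-5-methyl-2-(prop-1-en-2-yl)hex-5-en-1-yl]chroman-4-one, via silyl enol ether 28 (not isolated)
Conditions: Cu(OAc)2 (5 mol %), (S)-DTBM-SEGPHOS (5.5 mol %), (EtO)2MeSiH, toluene, 0 °C → rt; then AcOH/H2O, THF, 0 °C
Reagents that add atoms: none
Why: Proposed new method: the closest known reaction type is the asymmetric conjugate reduction of β,β-disubstituted cyclic enones and 2-alkylchromones by bisphosphine-ligated CuH (hydrocupration of the C=C bond with hydride delivered to the β-carbon, then σ-bond metathesis of the copper enolate with the silane to a silyl enol ether and fresh CuH); its use on a 5,7-dialkoxyflavone with an ortho-substituted 2-aryl group is not established, but the C4 carbonyl still polarises C2, the DTBM-SEGPHOS–CuH complex is among the most reactive of its class, C2 (S) should be set by ligand-controlled delivery of hydride to the Re face of C2, silyl enol ether 28 shields C4 from 1,2-reduction until the mild hydrolytic work-up, and the unactivated 1,1-disubstituted alkenes and the MOM ethers are not expected to react at this temperature.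

Step 15
Reactants: 29 (2S)-2-[2,4-bis(methoxymethoxy)phenyl]-5,7-bis(methoxymethoxy)-8-[(2R)-5-methyl-2-(prop-1-en-2-yl)hex-5-en-1-yl]chroman-4-one
Product: 30 remangiflavanone B, (2S)-2-(2,4-dihydroxyphenyl)-5,7-dihydroxy-8-[(2R)-5-methyl-2-(prop-1-en-2-yl)hex-5-en-1-yl]chroman-4-one
Conditions: 3 M aq. HCl, MeOH, 40 °C
Reagents that add atoms: none
Why: Acid-catalysed methanolysis of the four MOM acetals (transacetalisation to dimethoxymethane), run under the mildest conditions that still cleave aryl MOM ethers so that protonation of the isopropenyl group (chroman formation with the 7-OH) and ring-opening epimerisation at C2 stay slow; no stereocentre is formed or touched.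

**Compound list**

1 | (4R)-limonene 1,2-oxide, cis/trans mixture [(4R)-1-methyl-4-(prop-1-en-2-yl)-7-oxabicyclo[4.1.0]heptane] | CC12OC1C[C@@H](CC2)C(C)=C | starting material
2 | (3R)-6-oxo-3-(prop-1-en-2-yl)heptanal | CC(=O)CC[C@H](CC=O)C(C)=C | intermediate
3 | (3R)-6-oxo-3-(prop-1-en-2-yl)heptanoic acid | CC(=O)CC[C@H](CC(=O)O)C(C)=C | intermediate
4 | (3R)-6-methyl-3-(prop-1-en-2-yl)hept-6-enoic acid | C=C(C)CC[C@H](CC(=O)O)C(C)=C | intermediate
5 | 2-thioxopyridin-1(2H)-yl (3R)-6-methyl-3-(prop-1-en-2-yl)hept-6-enoate (Barton ester) | C=C(C)CC[C@H](CC(=O)ON1C=CC=CC1=S)C(C)=C | intermediate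
6 | (3S)-3-(iodomethyl)-2,6-dimethylhepta-1,6-diene | C=C(C)CC[C@H](CI)C(C)=C | intermediate
7 | phloroglucinol | Oc1cc(O)cc(O)c1 | starting material
8 | 3,5-bis(methoxymethoxy)phenol | COCOc1cc(O)cc(OCOC)c1 | intermediate
9 | 3,5-bis(methoxymethoxy)phenyl N-isopropylcarbamate | COCOc1cc(OCOC)cc(OC(=O)NC(C)C)c1 | intermediate
10 | 3,5-bis(methoxymethoxy)phenyl N-isopropyl-N-(trimethylsilyl)carbamate | COCOc1cc(OCOC)cc(OC(=O)N(C(C)C)[Si](C)(C)C)c1 | intermediate
11 | 2-lithio-3,5-bis(methoxymethoxy)phenyl N-isopropyl-N-(trimethylsilyl)carbamate | COCOc1cc(OCOC)c([Li])c(OC(=O)N(C(C)C)[Si](C)(C)C)c1 | intermediate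
12 | 2-iodo-3,5-bis(methoxymethoxy)phenyl N-isopropyl-N-(trimethylsilyl)carbamate | COCOc1cc(OCOC)c(I)c(OC(=O)N(C(C)C)[Si](C)(C)C)c1 | intermediate
13 | 2-iodo-3,5-bis(methoxymethoxy)phenyl N-isopropylcarbamate | COCOc1cc(OCOC)c(I)c(OC(=O)NC(C)C)c1 | intermediate
14 | [(2S)-5-methyl-2-(prop-1-en-2-yl)hex-5-en-1-yl]zinc iodide | C=C(C)CC[C@H](C[Zn]I)C(C)=C | intermediate
15 | 2-[(2R)-5-methyl-2-(prop-1-en-2-yl)hex-5-en-1-yl]-3,5-bis(methoxymethoxy)phenyl N-isopropylcarbamate | C=C(C)CC[C@H](Cc1c(OCOC)cc(OCOC)cc1OC(=O)NC(C)C)C(C)=C | intermediate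
16 | N-trimethylsilyl derivative of 15 | C=C(C)CC[C@H](Cc1c(OCOC)cc(OCOC)cc1OC(=O)N(C(C)C)[Si](C)(C)C)C(C)=C | intermediate
17 | 6-lithio derivative of 16 (lithium between the carbamate and an OMOM group) | C=C(C)CC[C@H](Cc1c(OCOC)cc(OCOC)c([Li])c1OC(=O)N(C(C)C)[Si](C)(C)C)C(C)=C | intermediate
18 | N-trimethylsilyl derivative of 19 | C=C(C)CC[C@H](Cc1c(OCOC)cc(OCOC)c(I)c1OC(=O)N(C(C)C)[Si](C)(C)C)C(C)=C | intermediate
19 | 2-iodo-6-[(2R)-5-methyl-2-(prop-1-en-2-yl)hex-5-en-1-yl]-3,5-bis(methoxymethoxy)phenyl N-isopropylcarbamate | C=C(C)CC[C@H](Cc1c(OCOC)cc(OCOC)c(I)c1OC(=O)NC(C)C)C(C)=C | intermediate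
20 | 2-iodo-6-[(2R)-5-methyl-2-(prop-1-en-2-yl)hex-5-en-1-yl]-3,5-bis(methoxymethoxy)phenol | C=C(C)CC[C@H](Cc1c(OCOC)cc(OCOC)c(I)c1O)C(C)=C | intermediate
21 | 2,4-dihydroxybenzaldehyde | O=Cc1ccc(O)cc1O | starting material
22 | 2,4-bis(methoxymethoxy)benzaldehyde | O=Cc1ccc(OCOC)cc1OCOC | intermediate
23 | 1-ethynyl-2,4-bis(methoxymethoxy)benzene | C#Cc1ccc(OCOC)cc1OCOC | intermediate
24 | carbon monoxide | [C-]#[O+] | starting material
25 | 3-[2,4-bis(methoxymethoxy)phenyl]-1-{2-hydroxy-4,6-bis(methoxymethoxy)-3-[(2R)-5-methyl-2-(prop-1-en-2-yl)hex-5-en-1-yl]phenyl}prop-2-yn-1-one | C=C(C)CC[C@H](Cc1c(OCOC)cc(OCOC)c(C(=O)C#Cc2ccc(OCOC)cc2OCOC)c1O)C(C)=C | intermediate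
26 | 3-[2,4-bis(methoxymethoxy)phenyl]-3-(diethylamino)-1-{2-hydroxy-4,6-bis(methoxymethoxy)-3-[(2R)-5-methyl-2-(prop-1-en-2-yl)hex-5-en-1-yl]phenyl}prop-2-en-1-one | C=C(C)CC[C@H](Cc1c(OCOC)cc(OCOC)c(C(=O)C=C(N(CC)CC)c2ccc(OCOC)cc2OCOC)c1O)C(C)=C | intermediate
27 | 2-[2,4-bis(methoxymethoxy)phenyl]-5,7-bis(methoxymethoxy)-8-[(2R)-5-methyl-2-(prop-1-en-2-yl)hex-5-en-1-yl]-4H-chromen-4-one | C=C(C)CC[C@H](Cc1c(OCOC)cc(OCOC)c2c1OC(c1ccc(OCOC)cc1OCOC)=CC2=O)C(C)=C | intermediate
28 | (2S)-2-[2,4-bis(methoxymethoxy)phenyl]-4-[diethoxy(methyl)silyloxy]-5,7-bis(methoxymethoxy)-8-[(2R)-5-methyl-2-(prop-1-en-2-yl)hex-5-en-1-yl]-2H-chromene | C=C(C)CC[C@H](Cc1c(OCOC)cc(OCOC)c2c1O[C@H](c1ccc(OCOC)cc1OCOC)C=C2O[Si](C)(OCC)OCC)C(C)=C | intermediate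
29 | (2S)-2-[2,4-bis(methoxymethoxy)phenyl]-5,7-bis(methoxymethoxy)-8-[(2R)-5-methyl-2-(prop-1-en-2-yl)hex-5-en-1-yl]chroman-4-one | C=C(C)CC[C@H](Cc1c(OCOC)cc(OCOC)c2c1O[C@H](c1ccc(OCOC)cc1OCOC)CC2=O)C(C)=C | intermediate
30 | remangiflavanone B | C=C(C)CC[C@H](Cc1c(O)cc(O)c2c1O[C@H](c1ccc(O)cc1O)CC2=O)C(=C)C | target

**Step count**

Total: 15 steps. Longest linear sequence: 10 steps (steps 1, 2, 3, 4, 8, 9, 10, 13, 14, 15).

**Steps most likely to fail**

1. Step 14 (Proposed new method). The hydrocupration may stall on the doubly donor-deactivated and hindered enone, hydride delivery may show poor facial selectivity, or the copper enolate may open ring C by β-elimination of the phenoxide. The fallback uses known chemistry, sets out from 20 and comes back at 29, and does not pass through the flavone. Stille coupling of 20 with tributyl(1-ethoxyvinyl)stannane (Pd(PPh3)4, toluene, 100 °C) should give the aryl enol ether F1, which is hydrolysed (1 M aq. HCl, THF, 0 °C) to the 2-hydroxyacetophenone F2. Claisen–Schmidt condensation of F2 with aldehyde 22 (KOH, EtOH, rt) gives the 2'-hydroxychalcone F3. Oxa-Michael closure (NaOAc, EtOH, reflux) gives the flavanone as a mixture of C2 epimers F4. Asymmetric transfer hydrogenation under kinetic-resolution conditions (RuCl(p-cymene)[(R,R)-TsDPEN], HCO2H/Et3N, EtOAc, rt) is expected to reduce the (2R)-epimer to the cis-flavan-4-ol F5 and to leave the (2S)-epimer, which is 29. At most half of the material is carried through unless F5 is recycled.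

2. Step 13. Slow oxidative addition at the electron-rich, doubly ortho-substituted C–I bond may let aminocarbonylation by diethylamine, direct alkyne coupling (then benzofuran formation) or 5-exo closure take over. The fallback sets out from 20 and 23 and comes back at 27; it forms C4a–C4 by polar acylation instead of CO insertion. Alkyne 23 is deprotonated (n-BuLi, THF, −78 °C) to the lithium acetylide F6, which is acylated with N-methoxy-N-methylcarbamoyl chloride to the propiolic Weinreb amide F7. Iodophenol 20 is converted with n-BuLi (2.1 equiv, THF, −78 °C) into the lithium 2-lithiophenoxide F8, which adds to F7 and gives ynone 25 on work-up. Treatment of 25 with Et2NH in EtOH (rt → 60 °C) passes through enaminone 26 and closes ring C to flavone 27.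

3. Step 15. Protonation of the isopropenyl group with capture of the tertiary cation by the freed 7-OH (chroman formation), addition of methanol or HCl to the alkenes, or acid-promoted epimerisation at C2 may accompany acetal cleavage. The fallback sets out from 29 and comes back at 30; it replaces Brønsted-acid solvolysis by a two-stage transprotection. TMSOTf and 2,2'-bipyridyl (CH2Cl2, 0 °C → rt) should convert the four aryl MOM ethers into the tetrakis(trimethylsilyl) ether F9, with the methoxymethyl groups leaving as N-(methoxymethyl)bipyridinium salt. Addition of water at rt then hydrolyses the silyl ethers to 30 without free strong acid.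

**Further compounds**

F1 | step 14 | 2-(1-ethoxyethenyl)-3,5-bis(methoxymethoxy)-6-[(2R)-5-methyl-2-(prop-1-en-2-yl)hex-5-en-1-yl]phenol | C=C(C)CC[C@H](Cc1c(OCOC)cc(OCOC)c(C(=C)OCC)c1O)C(C)=C
F2 | step 14 | 1-{2-hydroxy-4,6-bis(methoxymethoxy)-3-[(2R)-5-methyl-2-(prop-1-en-2-yl)hex-5-en-1-yl]phenyl}ethan-1-one | C=C(C)CC[C@H](Cc1c(OCOC)cc(OCOC)c(C(C)=O)c1O)C(C)=C
F3 | step 14 | (E)-3-[2,4-bis(methoxymethoxy)phenyl]-1-{2-hydroxy-4,6-bis(methoxymethoxy)-3-[(2R)-5-methyl-2-(prop-1-en-2-yl)hex-5-en-1-yl]phenyl}prop-2-en-1-one | C=C(C)CC[C@H](Cc1c(OCOC)cc(OCOC)c(C(=O)/C=C/c2ccc(OCOC)cc2OCOC)c1O)C(C)=C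
F4 | step 14 | 2-[2,4-bis(methoxymethoxy)phenyl]-5,7-bis(methoxymethoxy)-8-[(2R)-5-methyl-2-(prop-1-en-2-yl)hex-5-en-1-yl]chroman-4-one, mixture of C2 epimers | C=C(C)CC[C@H](Cc1c(OCOC)cc(OCOC)c2c1OC(c1ccc(OCOC)cc1OCOC)CC2=O)C(C)=C
F5 | step 14 | (2R,4R)-2-[2,4-bis(methoxymethoxy)phenyl]-5,7-bis(methoxymethoxy)-8-[(2R)-5-methyl-2-(prop-1-en-2-yl)hex-5-en-1-yl]chroman-4-ol | C=C(C)CC[C@H](Cc1c(OCOC)cc(OCOC)c2c1O[C@@H](c1ccc(OCOC)cc1OCOC)C[C@H]2O)C(C)=C
F6 | step 13 | lithium [2,4-bis(methoxymethoxy)phenyl]acetylide | [Li]C#Cc1ccc(OCOC)cc1OCOC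
F7 | step 13 | 3-[2,4-bis(methoxymethoxy)phenyl]-N-methoxy-N-methylprop-2-ynamide | CON(C)C(=O)C#Cc1ccc(OCOC)cc1OCOC
F8 | step 13 | lithium 2-lithio-3,5-bis(methoxymethoxy)-6-[(2R)-5-methyl-2-(prop-1-en-2-yl)hex-5-en-1-yl]phenoxide | C=C(C)CC[C@H](Cc1c(OCOC)cc(OCOC)c([Li])c1O[Li])C(C)=C
F9 | step 15 | (2S)-8-[(2R)-5-methyl-2-(prop-1-en-2-yl)hex-5-en-1-yl]-5,7-bis(trimethylsilyloxy)-2-[2,4-bis(trimethylsilyloxy)phenyl]chroman-4-one | C=C(C)CC[C@H](Cc1c(O[Si](C)(C)C)cc(O[Si](C)(C)C)c2c1O[C@H](c1ccc(O[Si](C)(C)C)cc1O[Si](C)(C)C)CC2=O)C(C)=C
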